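**Retrosynthetic overview**

1. The strategy rests on ring A (C4a, C5, C6, C7, C8, C8a), which is substituted on every carbon: O1 on C8a, hydroxyls on C7 and C5, the two-ring arm on C8, the three-ring arm on C6, the C4 carbonyl on C4a. The three oxygens are alike, so O1 must be singled out or the pyranone could close on the wrong side and swap the arms.
2. Ring C is cut last, at O1–C2 (Mitsunobu inversion of an (R)-β-hydroxy ester) and at C4–C4a (intramolecular Friedel–Crafts acylation). This leads back to a ring A phenol whose only free hydroxyl sits on C8a.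
3. Ring A is cut at C8a–C8 and C7–C6 by a thermal cyclobutenone/siloxyalkyne benzannulation. The ketene carbonyl becomes the free C8a–OH, the silyl ether becomes O–C7 and the ethyl ether O–C5.
4. Both partners come from arm benzylic bromides made by repeated benzylic Suzuki coupling, reduction and bromination. Ethoxyacetylide alkylation then ketene [2+2] gives the cyclobutenone. Ethynylation then acetylide oxidation and O-silylation gives the siloxyalkyne; a Kowalski-type homologation of the arylacetic ester is avoided because that ester would enolise under the strongly basic conditions.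
5. Order of ring formation: arm rings are bought, ring A is made in step 12, ring C in step 15; ring B (the C2 phenyl) arrives with the hydroxy ester.

Key step: step 12

Assumption: C2 is read from the SMILES as (S); ketene is drawn as a gas stream from an acetone-pyrolysis generator.

Notation: Ar8 = 2-(benzyloxy)-5-[2-(benzyloxy)benzyl]phenyl; Ar6 = 2-(benzyloxy)-5-{2-(benzyloxy)-5-[2-(benzyloxy)benzyl]benzyl}phenyl; atom numbers are those of the flavanone.

**Route**

Step 1
Reactants: 1 2-(benzyloxy)benzyl alcohol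
Product: 2 2-(benzyloxy)benzyl bromide
Conditions: PBr3 (0.4 equiv), CH2Cl2, 0 °C
Reagents that add atoms: phosphorus tribromide, BrP(Br)Br
Why: Bromination of a benzylic alcohol with PBr3 (SN2 on the phosphite ester) is fast at 0 °C and should leave the aryl benzyl ether alone.

Step 2
Reactants: 2 2-(benzyloxy)benzyl bromide; 3 4-(benzyloxy)-3-formylphenylboronic acid
Product: 4 2-(benzyloxy)-5-[2-(benzyloxy)benzyl]benzaldehyde
Conditions: Pd(PPh3)4 (3 mol%), K3PO4, toluene/H2O (10:1), 80 °C
Reagents that add atoms: none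
Why: Benzylic Suzuki–Miyaura coupling (oxidative addition of zerovalent palladium into the benzylic C–Br bond, transmetalation, reductive elimination) fixes the new CH2 para to the benzyloxy group and meta to the formyl group, a regiochemistry that phenol benzylation would not guarantee.

Step 3
Reactants: 4 2-(benzyloxy)-5-[2-(benzyloxy)benzyl]benzaldehyde
Product: 5 Ar8-methanol
Conditions: NaBH4, THF/MeOH, 0 °C
Reagents that add atoms: none
Why: Borohydride reduction of an aryl aldehyde is chemoselective and touches neither the benzyl ethers nor the diarylmethane.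

Step 4
Reactants: 5 Ar8-methanol
Product: 6 Ar8-methyl bromide
Conditions: PBr3 (0.4 equiv), CH2Cl2, 0 °C
Reagents that add atoms: phosphorus tribromide, BrP(Br)Br
Why: Same benzylic alcohol bromination as in step 1; the ortho-alkoxy benzylic bromide is reactive and should be used without storage.

Step 5
Reactants: 6 Ar8-methyl bromide; 3 4-(benzyloxy)-3-formylphenylboronic acid
Product: 7 2-(benzyloxy)-5-{2-(benzyloxy)-5-[2-(benzyloxy)benzyl]benzyl}benzaldehyde
Conditions: Pd(PPh3)4 (3 mol%), K3PO4, toluene/H2O (10:1), 80 °C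
Reagents that add atoms: none
Why: A second benzylic Suzuki–Miyaura coupling adds the third ring with the same para/ortho pattern as step 2.

Step 6
Reactants: 7 three-ring aldehyde
Product: 8 Ar6-methanol
Conditions: NaBH4, THF/MeOH, 0 °C
Reagents that add atoms: none
Why: Chemoselective borohydride reduction of the aldehyde, as in step 3.

Step 7
Reactants: 8 Ar6-methanol
Product: 9 Ar6-methyl bromide
Conditions: PBr3 (0.4 equiv), CH2Cl2, 0 °C
Reagents that add atoms: phosphorus tribromide, BrP(Br)Br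
Why: Benzylic alcohol bromination as in steps 1 and 4.

Step 8
Reactants: 9 Ar6-methyl bromide; 10 ethoxyacetylene
Product: 12 1-ethoxy-3-(Ar6)prop-1-yne, via lithium ethoxyacetylide 11 (not isolated)
Conditions: n-BuLi, THF, −78 °C; then 9, HMPA, −78 °C → rt
Reagents that add atoms: none
Why: SN2 alkylation of a lithium alkoxyacetylide by a reactive benzylic bromide, with HMPA to raise the nucleophilicity of the acetylide; the acid-sensitive ynol ether should be used crude after basic work-up.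

Step 9
Reactants: 12 1-ethoxy-3-(Ar6)prop-1-yne
Product: 13 3-ethoxy-2-(Ar6-methyl)cyclobut-2-en-1-one
Conditions: CH2=C=O (gas, excess), CH2Cl2, 0 °C → rt
Reagents that add atoms: ketene, C=C=O
Why: [2+2] cycloaddition of ketene with an ynol ether, in which the nucleophilic alkyne carbon (the one bearing the arylmethyl group) bonds to the ketene carbonyl carbon, so the arm ends up on C2 and the ethoxy group on C3 of a stable vinylogous ester.

Step 10
Reactants: 6 Ar8-methyl bromide
Product: 14 3-(Ar8)prop-1-yne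
Conditions: HC≡CMgBr (3 equiv), CuCl (10 mol%), THF, 0 → 50 °C
Reagents that add atoms: ethynylmagnesium bromide, C#C[Mg]Br
Why: Copper-catalysed coupling of an alkynyl Grignard reagent with a benzylic bromide; the excess of Grignard reagent should suppress a second alkylation of the product acetylide.

Step 11
Reactants: 14 3-(Ar8)prop-1-yne
Product: 17 triisopropyl{[3-(Ar8)prop-1-yn-1-yl]oxy}silane, via lithium acetylide 15 (not isolated), via lithium ynolate 16 (not isolated)
Conditions: LiN(SiMe3)2, THF, −78 °C; LiOOt-Bu (from t-BuOOH and LiN(SiMe3)2), −78 → 0 °C; i-Pr3SiOTf, −78 → 0 °C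
Reagents that add atoms: tert-butyl hydroperoxide, CC(C)(C)OO; triisopropylsilyl trifluoromethanesulfonate, CC(C)[Si](OS(=O)(=O)C(F)(F)F)(C(C)C)C(C)C
Why: Oxenoid oxygen transfer from lithium tert-butyl peroxide to the lithium acetylide gives the ynolate, which the bulky silyl triflate traps on oxygen; the amide base is too weak to remove the benzylic–propargylic protons, the flaw of the ester-homologation alternative.

Step 12
Reactants: 13 3-ethoxy-2-(Ar6-methyl)cyclobut-2-en-1-one; 17 triisopropylsiloxyalkyne of the two-ring arm (1.3 equiv)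
Product: 22 5-ethoxy-2-(Ar8-methyl)-4-(Ar6-methyl)-3-(triisopropylsilyloxy)phenol, via vinylketene 18 (not isolated), via vinylcyclobutenone adduct 19 (not isolated), via dienylketene 20 (not isolated), via cyclohexadienone 21 (not isolated)
Conditions: toluene, 110 °C then 145 °C (sealed tube)
Reagents that add atoms: none
Why: Danheiser benzannulation: on heating, 13 undergoes four-electron electrocyclic opening to vinylketene 18, whose carbonyl carbon is attacked by the nucleophilic, arm-bearing carbon of the silyloxy-polarised alkyne 17 in a [2+2] cycloaddition (C8a–C8 and C7–C6 formed) to give 19. A second four-electron opening gives dienylketene 20, and ring A is closed by a six-electron disrotatory electrocyclisation that joins C8a to C4a (21), followed by tautomerisation to the phenol. The closest known reaction type is the thermal benzannulation of 2,3-dialkylcyclobutenones with triisopropylsiloxyalkynes to resorcinol monosilyl ethers; the ethoxy group is a spectator that becomes the C5 ether, and because it stabilises 13 as a vinylogous ester a higher temperature is planned for the first opening. No stereocentre is formed. The selectivity required is regiochemical and polarity alone secures it: the alkyne can bond to the ketene carbonyl only through the carbon remote from oxygen, so the two-ring arm lands next to the free hydroxyl and the three-ring arm between the two ether oxygens, while the three oxygens come from three sources (ketene carbonyl, silyl ether, ethyl ether). The slight excess of 17 should keep the hindered product phenol from being acylated by unconsumed 18.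

Step 13
Reactants: 22 ring A phenol; 23 ethyl (R)-3-hydroxy-3-phenylpropanoate (2.5 equiv)
Product: 24 ethyl (3S)-3-[5-ethoxy-2-(Ar8-methyl)-4-(Ar6-methyl)-3-(triisopropylsilyloxy)phenoxy]-3-phenylpropanoate
Conditions: PPh3, DIAD, toluene, 0 °C → rt
Reagents that add atoms: none
Why: Mitsunobu etherification: the only free phenol (C8a–OH) displaces the benzylic oxyphosphonium group by SN2 with inversion, so the (R)-alcohol gives the (S)-ether carbon that becomes C2; low temperature and excess 23 should offset elimination to ethyl cinnamate.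

Step 14
Reactants: 24 (S)-aryloxy ester
Product: 25 (3S)-3-[5-ethoxy-2-(Ar8-methyl)-4-(Ar6-methyl)-3-(triisopropylsilyloxy)phenoxy]-3-phenylpropanoic acid
Conditions: LiOH, THF/MeOH/H2O, 0 °C → rt; then aq. HCl to pH 3
Reagents that add atoms: lithium hydroxide, [Li+].[OH-]
Why: Saponification: hydroxide addition to the ester carbonyl should outrun enolisation and β-elimination of the electron-rich aryloxide, the carboxylate once formed is inert, and the silyl ether flanked by two benzylic groups should survive.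

Step 15
Reactants: 25 (S)-aryloxy acid
Product: 26 (2S)-5-ethoxy-8-(Ar8-methyl)-6-(Ar6-methyl)-2-phenyl-7-(triisopropylsilyloxy)chroman-4-one
Conditions: (CF3CO)2O, CH2Cl2, 0 °C → rt
Reagents that add atoms: none
Why: Intramolecular Friedel–Crafts acylation through the mixed trifluoroacetic anhydride: C4a is the only open position of ring A and is ortho to O1, ortho to OEt and para to the silyloxy group, so the six-membered ring should close without a metal Lewis acid and without touching C2.

Step 16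
Reactants: 26 silylated flavanone
Product: 27 (2S)-5-ethoxy-7-hydroxy-8-(Ar8-methyl)-6-(Ar6-methyl)-2-phenylchroman-4-one
Conditions: Bu4NF, AcOH, THF, 0 °C
Reagents that add atoms: none
Why: Fluoride cleavage of an aryl silyl ether para to the carbonyl, buffered with acetic acid so that no phenoxide or enolate forms that could open the pyranone by retro-oxa-Michael reaction and racemise C2.

Step 17
Reactants: 27 7-hydroxy flavanone
Product: 28 sarmentosumin D
Conditions: BCl3 (excess), C6HMe5 (excess), CH2Cl2, −78 → 0 °C; MeOH/H2O quench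
Reagents that add atoms: none
Why: Lewis-acid dealkylation: BCl3 cleaves the five aryl benzyl ethers at low temperature with pentamethylbenzene trapping the benzyl cations, and on warming removes the C5 ethyl group through the six-membered boron chelate with the C4 carbonyl; no base is present, so C2 should stay (S).

**Compound list**

1 | 2-(benzyloxy)benzyl alcohol | OCc1ccccc1OCc1ccccc1 | starting material
2 | 2-(benzyloxy)benzyl bromide | BrCc1ccccc1OCc1ccccc1 | intermediate
3 | 4-(benzyloxy)-3-formylphenylboronic acid | O=Cc1cc(B(O)O)ccc1OCc1ccccc1 | starting material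
4 | 2-(benzyloxy)-5-[2-(benzyloxy)benzyl]benzaldehyde | O=Cc1cc(Cc2ccccc2OCc2ccccc2)ccc1OCc1ccccc1 | intermediate
5 | {2-(benzyloxy)-5-[2-(benzyloxy)benzyl]phenyl}methanol | OCc1cc(Cc2ccccc2OCc2ccccc2)ccc1OCc1ccccc1 | intermediate
6 | 1-(benzyloxy)-4-[2-(benzyloxy)benzyl]-2-(bromomethyl)benzene | BrCc1cc(Cc2ccccc2OCc2ccccc2)ccc1OCc1ccccc1 | intermediate
7 | 2-(benzyloxy)-5-{2-(benzyloxy)-5-[2-(benzyloxy)benzyl]benzyl}benzaldehyde | O=Cc1cc(Cc2cc(Cc3ccccc3OCc3ccccc3)ccc2OCc2ccccc2)ccc1OCc1ccccc1 | intermediate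
8 | (2-(benzyloxy)-5-{2-(benzyloxy)-5-[2-(benzyloxy)benzyl]benzyl}phenyl)methanol | OCc1cc(Cc2cc(Cc3ccccc3OCc3ccccc3)ccc2OCc2ccccc2)ccc1OCc1ccccc1 | intermediate
9 | 1-(benzyloxy)-4-{2-(benzyloxy)-5-[2-(benzyloxy)benzyl]benzyl}-2-(bromomethyl)benzene | BrCc1cc(Cc2cc(Cc3ccccc3OCc3ccccc3)ccc2OCc2ccccc2)ccc1OCc1ccccc1 | intermediate
10 | ethoxyacetylene | C#COCC | starting material
11 | lithium ethoxyacetylide | [Li]C#COCC | intermediate
12 | 1-ethoxy-3-(Ar6)prop-1-yne | CCOC#CCc1cc(Cc2cc(Cc3ccccc3OCc3ccccc3)ccc2OCc2ccccc2)ccc1OCc1ccccc1 | intermediate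
13 | 3-ethoxy-2-(Ar6-methyl)cyclobut-2-en-1-one | CCOC1=C(Cc2cc(Cc3cc(Cc4ccccc4OCc4ccccc4)ccc3OCc3ccccc3)ccc2OCc2ccccc2)C(=O)C1 | intermediate
14 | 3-(Ar8)prop-1-yne | C#CCc1cc(Cc2ccccc2OCc2ccccc2)ccc1OCc1ccccc1 | intermediate
15 | lithium acetylide of 14 | [Li]C#CCc1cc(Cc2ccccc2OCc2ccccc2)ccc1OCc1ccccc1 | intermediate
16 | lithium ynolate of the two-ring arm | [Li]OC#CCc1cc(Cc2ccccc2OCc2ccccc2)ccc1OCc1ccccc1 | intermediate
17 | triisopropyl{[3-(Ar8)prop-1-yn-1-yl]oxy}silane | CC(C)[Si](C(C)C)(C(C)C)OC#CCc1cc(Cc2ccccc2OCc2ccccc2)ccc1OCc1ccccc1 | intermediate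
18 | 3-ethoxy-2-(Ar6-methyl)buta-1,3-dien-1-one (vinylketene) | C=C(OCC)C(Cc1cc(Cc2cc(Cc3ccccc3OCc3ccccc3)ccc2OCc2ccccc2)ccc1OCc1ccccc1)=C=O | intermediate
19 | 4-(1-ethoxyvinyl)-4-(Ar6-methyl)-2-(Ar8-methyl)-3-(triisopropylsilyloxy)cyclobut-2-en-1-one (racemic) | C=C(OCC)C1(Cc2cc(Cc3cc(Cc4ccccc4OCc4ccccc4)ccc3OCc3ccccc3)ccc2OCc2ccccc2)C(=O)C(Cc2cc(Cc3ccccc3OCc3ccccc3)ccc2OCc2ccccc2)=C1O[Si](C(C)C)(C(C)C)C(C)C | intermediate
20 | 5-ethoxy-4-(Ar6-methyl)-2-(Ar8-methyl)-3-(triisopropylsilyloxy)hexa-1,3,5-trien-1-one (dienylketene, vinyl cis to ketene) | C=C(OCC)/C(Cc1cc(Cc2cc(Cc3ccccc3OCc3ccccc3)ccc2OCc2ccccc2)ccc1OCc1ccccc1)=C(O[Si](C(C)C)(C(C)C)C(C)C)\C(Cc1cc(Cc2ccccc2OCc2ccccc2)ccc1OCc1ccccc1)=C=O | intermediate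
21 | 5-ethoxy-4-(Ar6-methyl)-2-(Ar8-methyl)-3-(triisopropylsilyloxy)cyclohexa-2,4-dien-1-one | CCOC1=C(Cc2cc(Cc3cc(Cc4ccccc4OCc4ccccc4)ccc3OCc3ccccc3)ccc2OCc2ccccc2)C(O[Si](C(C)C)(C(C)C)C(C)C)=C(Cc2cc(Cc3ccccc3OCc3ccccc3)ccc2OCc2ccccc2)C(=O)C1 | intermediate
22 | 5-ethoxy-2-(Ar8-methyl)-4-(Ar6-methyl)-3-(triisopropylsilyloxy)phenol | CCOc1cc(O)c(Cc2cc(Cc3ccccc3OCc3ccccc3)ccc2OCc2ccccc2)c(O[Si](C(C)C)(C(C)C)C(C)C)c1Cc1cc(Cc2cc(Cc3ccccc3OCc3ccccc3)ccc2OCc2ccccc2)ccc1OCc1ccccc1 | intermediate
23 | ethyl (R)-3-hydroxy-3-phenylpropanoate | CCOC(=O)C[C@H](c1ccccc1)O | starting material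
24 | ethyl (3S)-3-[5-ethoxy-2-(Ar8-methyl)-4-(Ar6-methyl)-3-(triisopropylsilyloxy)phenoxy]-3-phenylpropanoate | CCOC(=O)C[C@@H](c1ccccc1)Oc1cc(OCC)c(Cc2cc(Cc3cc(Cc4ccccc4OCc4ccccc4)ccc3OCc3ccccc3)ccc2OCc2ccccc2)c(O[Si](C(C)C)(C(C)C)C(C)C)c1Cc1cc(Cc2ccccc2OCc2ccccc2)ccc1OCc1ccccc1 | intermediate
25 | (3S)-3-[5-ethoxy-2-(Ar8-methyl)-4-(Ar6-methyl)-3-(triisopropylsilyloxy)phenoxy]-3-phenylpropanoic acid | OC(=O)C[C@@H](c1ccccc1)Oc1cc(OCC)c(Cc2cc(Cc3cc(Cc4ccccc4OCc4ccccc4)ccc3OCc3ccccc3)ccc2OCc2ccccc2)c(O[Si](C(C)C)(C(C)C)C(C)C)c1Cc1cc(Cc2ccccc2OCc2ccccc2)ccc1OCc1ccccc1 | intermediate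
26 | (2S)-5-ethoxy-8-(Ar8-methyl)-6-(Ar6-methyl)-2-phenyl-7-(triisopropylsilyloxy)chroman-4-one | O=C1C[C@@H](c2ccccc2)Oc2c(Cc3cc(Cc4ccccc4OCc4ccccc4)ccc3OCc3ccccc3)c(O[Si](C(C)C)(C(C)C)C(C)C)c(Cc3cc(Cc4cc(Cc5ccccc5OCc5ccccc5)ccc4OCc4ccccc4)ccc3OCc3ccccc3)c(OCC)c21 | intermediate
27 | (2S)-5-ethoxy-7-hydroxy-8-(Ar8-methyl)-6-(Ar6-methyl)-2-phenylchroman-4-one | O=C1C[C@@H](c2ccccc2)Oc2c(Cc3cc(Cc4ccccc4OCc4ccccc4)ccc3OCc3ccccc3)c(O)c(Cc3cc(Cc4cc(Cc5ccccc5OCc5ccccc5)ccc4OCc4ccccc4)ccc3OCc3ccccc3)c(OCC)c21 | intermediate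
28 | sarmentosumin D, (2S) | O=C1C[C@@H](c2ccccc2)Oc2c(Cc3cc(Cc4ccccc4O)ccc3O)c(O)c(Cc3cc(Cc4cc(Cc5ccccc5O)ccc4O)ccc3O)c(O)c21 | target

**Step count and risks**

Total step count: 17. Longest linear sequence: 15 steps (steps 1–9, then 12–17).

Steps most likely to fail:

1. Step 12. The vinylogous-ester stabilisation of the cyclobutenone may slow the first electrocyclic opening so much that, at the temperature then needed, the siloxyalkyne isomerises to a silylketene or the product phenol is acylated by vinylketene. The fallback generates the same vinylketene at room temperature by 1,4-dehydrochlorination instead of ring opening. It sets out from bromide 9: alkylation of ethyl acetoacetate (NaH, THF) should give ethyl 2-(Ar6-methyl)-3-oxobutanoate F1; HC(OEt)3 with catalytic H2SO4 in EtOH should give the enol ether ethyl 3-ethoxy-2-(Ar6-methyl)but-2-enoate F2; KOH in EtOH/H2O at reflux with cold acidification should give 3-ethoxy-2-(Ar6-methyl)but-2-enoic acid F3; oxalyl chloride should give 3-ethoxy-2-(Ar6-methyl)but-2-enoyl chloride F4. Slow addition of Et3N to F4 and siloxyalkyne 17 in CH2Cl2 should form 18 and trap it as 19; warming to 80 °C in toluene then carries 19 through 20 and 21, and the route is rejoined at 22.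

2. Step 13. The activated β-hydroxy ester may eliminate to ethyl cinnamate faster than the hindered phenol attacks, and any ionisation at the benzylic carbon would erode the configuration of C2. The fallback uses a carbinol without an acidifying β-carbonyl. It sets out from 22: Mitsunobu reaction with commercial (R)-3-chloro-1-phenylpropan-1-ol (PPh3, DIAD) should give with inversion the (1S)-3-chloro-1-phenylpropyl aryl ether F5; CsOAc in DMF should give the (3S)-3-aryloxy-3-phenylpropyl acetate F6; K2CO3 in MeOH at 0 °C should give the (3S)-3-aryloxy-3-phenylpropan-1-ol F7; TEMPO with PhI(OAc)2 in MeCN/H2O should oxidise it through the (3S)-3-aryloxy-3-phenylpropanal F8, not isolated, to the acid, and the route is rejoined at 25.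

3. Step 17. The chelated ethyl ether may be cleaved too slowly, benzyl cations may alkylate the electron-rich rings, and prolonged Lewis acid may open the pyranone (loss of C2 configuration) or detach an ortho-hydroxybenzyl arm. The fallback separates the two deprotections so that no benzyl cation is formed and the Lewis acid serves one ether only. It sets out from 27: hydrogenolysis (H2, Pd/C, EtOAc/MeOH, rt) should give the 5-O-ethyl ether of sarmentosumin D F9; chelation-controlled de-ethylation with MgI2 in Et2O/toluene, with mild warming, then gives the C5 phenol, and the route is rejoined at 28.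

**Further compounds**

F1 | step 12 | ethyl 2-(Ar6-methyl)-3-oxobutanoate (racemic) | CCOC(=O)C(Cc1cc(Cc2cc(Cc3ccccc3OCc3ccccc3)ccc2OCc2ccccc2)ccc1OCc1ccccc1)C(C)=O
F2 | step 12 | ethyl 3-ethoxy-2-(Ar6-methyl)but-2-enoate | CCOC(=O)C(Cc1cc(Cc2cc(Cc3ccccc3OCc3ccccc3)ccc2OCc2ccccc2)ccc1OCc1ccccc1)=C(C)OCC
F3 | step 12 | 3-ethoxy-2-(Ar6-methyl)but-2-enoic acid | OC(=O)C(Cc1cc(Cc2cc(Cc3ccccc3OCc3ccccc3)ccc2OCc2ccccc2)ccc1OCc1ccccc1)=C(C)OCC
F4 | step 12 | 3-ethoxy-2-(Ar6-methyl)but-2-enoyl chloride | ClC(=O)C(Cc1cc(Cc2cc(Cc3ccccc3OCc3ccccc3)ccc2OCc2ccccc2)ccc1OCc1ccccc1)=C(C)OCC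
F5 | step 13 | (1S)-3-chloro-1-phenylpropyl ether of phenol 22 | ClCC[C@@H](c1ccccc1)Oc1cc(OCC)c(Cc2cc(Cc3cc(Cc4ccccc4OCc4ccccc4)ccc3OCc3ccccc3)ccc2OCc2ccccc2)c(O[Si](C(C)C)(C(C)C)C(C)C)c1Cc1cc(Cc2ccccc2OCc2ccccc2)ccc1OCc1ccccc1
F6 | step 13 | (3S)-3-aryloxy-3-phenylpropyl acetate | CC(=O)OCC[C@@H](c1ccccc1)Oc1cc(OCC)c(Cc2cc(Cc3cc(Cc4ccccc4OCc4ccccc4)ccc3OCc3ccccc3)ccc2OCc2ccccc2)c(O[Si](C(C)C)(C(C)C)C(C)C)c1Cc1cc(Cc2ccccc2OCc2ccccc2)ccc1OCc1ccccc1
F7 | step 13 | (3S)-3-aryloxy-3-phenylpropan-1-ol | OCC[C@@H](c1ccccc1)Oc1cc(OCC)c(Cc2cc(Cc3cc(Cc4ccccc4OCc4ccccc4)ccc3OCc3ccccc3)ccc2OCc2ccccc2)c(O[Si](C(C)C)(C(C)C)C(C)C)c1Cc1cc(Cc2ccccc2OCc2ccccc2)ccc1OCc1ccccc1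
F8 | step 13 | (3S)-3-aryloxy-3-phenylpropanal | O=CC[C@@H](c1ccccc1)Oc1cc(OCC)c(Cc2cc(Cc3cc(Cc4ccccc4OCc4ccccc4)ccc3OCc3ccccc3)ccc2OCc2ccccc2)c(O[Si](C(C)C)(C(C)C)C(C)C)c1Cc1cc(Cc2ccccc2OCc2ccccc2)ccc1OCc1ccccc1
F9 | step 17 | 5-O-ethyl ether of sarmentosumin D, (2S) | O=C1C[C@@H](c2ccccc2)Oc2c(Cc3cc(Cc4ccccc4O)ccc3O)c(O)c(Cc3cc(Cc4cc(Cc5ccccc5O)ccc4O)ccc3O)c(OCC)c21
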